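At the late end of the runs, isomer of the product over target reads 0.204 in gamma, 0.109 in zeta and 0.103 in alpha. Each isomer reading carries a scatter of 2 percentage points, so I can't read a trend from these last points, and I pool each run instead.

| setting | gamma | zeta | alpha | flask |
|---|---|---|---|---|
| starting material | 0.16 M | 0.16 M | 0.16 M | 0.16 M |
| reagent | 1.1 equiv | 1.1 equiv | 2.2 equiv | 1.10 equiv |
| protic impurity | 0.11 M | 0.18 M | 0.080 M | 0.0800 M |
| remark | run made earlier | run made earlier | run made earlier |  |
| time |  |  |  | 40 min |

| run | time / min | isomer of the product / % | target / % |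
|---|---|---|---|
| gamma | 1.50 | 2 | 11 |
| gamma | 5.00 | 1 | 26 |
| gamma | 10.0 | 4 | 41 |
| gamma | 15.0 | 8 | 45 |
| gamma | 20.0 | 5 | 55 |
| gamma | 25.0 | 9 | 56 |
| gamma | 30.0 | 11 | 54 |
| zeta | 1.50 | 0 | 13 |
| zeta | 5.00 | 5 | 24 |
| zeta | 10.0 | 3 | 39 |
| zeta | 15.0 | 4 | 43 |
| zeta | 20.0 | 4 | 50 |
| zeta | 25.0 | 8 | 47 |
| zeta | 30.0 | 6 | 55 |
| alpha | 6.00 | 10 | 54 |
| alpha | 12.0 | 7 | 64 |
| alpha | 20.0 | 11 | 75 |
| alpha | 25.0 | 5 | 78 |
| alpha | 30.0 | 8 | 78 |

(standard deviation of a reading: 2 percentage points)



* ratio of isomer of the product to target at 8.0 s
* ratio of isomer of the product to target at 2.0 min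
* ratio of isomer of the product to target at 40 min
* which of isomer of the product and target there is more of at 40 min

I call the isomer Q and the target P, both in percent of the starting material charged. Summing down each table, ΣQ/ΣP is 0.139 in gamma. Zeta has more protic impurity than gamma and gives 0.111. Alpha has twice the reagent of gamma and also less protic impurity, and gives 0.117, between the other two. I read no trend with either setting in these pooled ratios.

So I suppose that both products come from starting material and reagent, at rates k_Q[starting material][reagent] and k_P[starting material][reagent], where k_Q and k_P are rate constants. Dividing one rate by the other cancels the concentrations, so dQ/dP = k_Q/k_P. Integrated from zero, this gives Q = sP. I take s, the selectivity factor, as the fixed ratio of isomer to target, and the mean of the pooled readings gives 0.122.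

My reckoning is therefore 0.122 at all asked times, with target ahead.

The forecast gives 0.11, 0.12 and 0.14, with target ahead, reading “parallel products with a fixed ratio”. It stands below my value early and above it late.

The flask gives 0.118 at 8.0 s, 0.119 at 2.0 min and 0.129 at 40 min, with target ahead.

target → over-reaction product (k = 3.80 × 10⁻⁵ /min); starting material + reagent ⇌ target (K = 74.0 /M, k = 0.490 /M/min); starting material + protic impurity → quenched substrate (k = 0.180 /M/min); starting material + reagent ⇌ isomer of the product (K = 16.0 /M, k = 0.0580 /M/min) Its target stands at 60.1 %, and s turns that into 7.33 % of isomer, where the flask holds 7.76 %. The neighbour charged with 0.440 equiv of reagent ends with 30.7 % of target at 40.0 min. There s gives 3.75 % of isomer, and the neighbour holds 3.95 %, a ratio of 0.129. Starting material is the largest share in that neighbour, at 40.8 %.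

(The numbers in the tables stem from a simulated flask for an exercise; scatter was added.)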